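# Proposed total synthesis of CNP0179010.1 (compound 30)

## Analysis of the target

Target 30 is a longipinane-type sesquiterpenoid triester. It is numbered here as tricyclo[5.4.0.0^{2,8}]undecane (C1–C11), with C12 the CH2O carbon on C6. A cyclobutane C1–C2–C8–C7 has its diagonal C1/C8 spanned by the enone bridge C11(=O)–C10=C9(CH3), a verbenone-type bicyclo[3.1.1]heptenone. Its other diagonal C2/C7 is spanned by C3–C4–C5–C6, a seven-membered ring (bicyclo[4.1.1]octane).

There are seven stereocentres (1R,2R,3R,5R,6S,7S,8R). C1, C2, C7 and C8 are tied together by the two bridges, so only their absolute sense is open. C3, C5 and C6 lie on the flexible four-carbon bridge: C3–O and C12 are cis, and C5–O is trans to both and cis to the C6 methyl group.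

The cyclobutane with its four-carbon bridge is almost mirror-symmetric, because C1 and C8 are both CH bridgeheads and only the remote enone tells the two faces of the seven-membered ring apart. C3, C5 and C6 therefore cannot be set by the core; one needs reagent control and the others must be relayed from it.

The C3 and C5 carbinols are both neopentyl and alike, yet carry different acyl groups. The differentiation of senecioate, acetate and angelate has to come from the way the oxygens are made.

Sensitive groups are: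
- the angelate (Z to E isomerisation to the tiglate),
- the senecioate (deconjugation if introduced through the acyl chloride),
- 1,3-related acyloxy groups (migration, β-elimination next to a ketone),
- the acid-labile strained pinane-type core and the enone.

The feature that invites the key step: C7 is a one-carbon bridge between two CH bridgeheads, C8 carries C9 with its methyl group, and C2 is quaternary with one carbon syn and one anti to the enone bridge. A C7 cyclobutanone with a C9 methylidene group is exactly the product of an intramolecular vinylketene–alkene [2+2] cycloaddition. In that reaction C2 comes from a trisubstituted alkene of defined geometry, and the C11 oxygen can serve as a temporary stereocentre.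

The synthesis is hard because of the doubly 1,3-bridged cyclobutane, the two quaternary carbons C2 and C6, and three different esters on a base- and acid-sensitive skeleton.

## Retrosynthetic reasoning

**Enone (30 ⇒ 28).** The C9=C10–C11=O enone is taken back to a C11 carbinol next to a C9 methylidene group (28). Oxidation gives the β,γ-unsaturated ketone 29, which moves into conjugation. The cut is made here because the C11 oxygen, as a silyl ether, can then be the one stereocentre set by catalysis in the acyclic precursor and is destroyed at the end.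

**Esters (28 ⇒ 23 ⇒ 20 ⇒ 19).** The angelate is removed first; it goes on last, on the only primary hydroxyl of diol 23, from acid 24. The acetate is removed next. The senecioate and the C5 carbinol are cut together: an Evans–Tishchenko reaction of β-hydroxy ketone 19 with aldehyde 3 makes the anti C5–OH and acylates O3 in one event. This differentiates the two neopentyl carbinols. C12 stays an allyl ester until the ketone is gone (21, 23).

**C6 and the seven-membered ring (19 ⇒ 18 ⇒ 17).** The C6 methyl group is cut from β-keto ester 18, with C-methylation under control of the C3 hydroxyl. The C5–C6 bond is cut as a Claisen-type acylation of the C6 ester enolate by the β-lactone of 17. Nucleophile (C6) and electrophile (C5) are then both in place after one two-carbon addition at C3, and the lactone releases the free C3–OH that steps 13 and 14 need.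

**C3 (17 ⇒ 16).** C3–C4 is cut as a catalytic asymmetric acyl halide–aldehyde cyclocondensation on the non-enolisable aldehyde 16. The catalyst sets C3, the first stereocentre of the seven-membered ring, where the core gives no bias.

**C6–C7 (16 ⇒ 15 ⇒ 14 ⇒ 12).** The C7–C6 bond, with its hydrogen on C7, is cut back to the C7 ketone of 12 by olefination with phosphonate 13 and conjugate reduction. Hydride can reach C7 only from the side of the three-carbon bridge, which puts C6 on the same side as C3.

**Key disconnection (12 ⇒ 11 ⇒ 9).** Cutting C1–C7 and C2–C8 opens the cyclobutane and the six-membered ring at once and leads to the acyclic vinylketene 11, made from dienoic acid 9. These bonds are chosen because the carbonyl carbon of a ketene becomes a one-carbon bridge (C7), its α-carbon becomes the bridgehead that bears the methylidene carbon (C8/C9), and the E-alkene C1=C2 becomes the quaternary C2. The forward reaction must give the crossed adduct, and the C11 silyloxy group must decide the face.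

**Acyclic precursor (9 ⇒ 6 ⇒ 4 ⇒ 2 + 3).** The C3 oxygen is cut back to an allylic oxidation of the E-methyl group of 5. The C10–C11 bond is cut to a catalytic enantioselective vinylogous aldol addition of silyl dienolate 2 (from ester 1) to aldehyde 3.

## Alternatives that were turned down

Alternative 1: the textbook cyclobutane disconnection, a [2+2] photocycloaddition. Cutting C1–C7 and C2–C8 photochemically leads to the eleven-membered cross-conjugated trienone A1; the forward key step would be a transannular crossed enone–alkene [2+2] cycloaddition. It was turned down for four reasons.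
- The only monocyclic [2+2] precursor of a cyclobutane bridged across both diagonals is this eleven-membered ring. Making it with three stereocentres, a quaternary C6 and three defined alkene geometries (1E,7E,9Z) costs more than the cycloaddition saves.
- C1 and C8 are linked by three atoms, so the rule of five favours 1,5-closure to the fused bicyclo[3.2.0] adduct and not the crossed bicyclo[3.1.1] adduct.
- The triplet 1,4-biradical can rotate before closure, so the geometry of C1=C2 is not passed on cleanly to the quaternary C2.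
- The angelate would isomerise under irradiation.
- A shorter ten-membered 1,5-diene variant would need a ring expansion afterwards.

Alternative 2: chiral pool. Ten carbons of 30 map onto (1S,5S)-verbenone A2. Its photochemical 1,3-shift would give chrysanthenone A3, which already has the C7 carbonyl, the C9 methyl-bearing alkene and the gem-dimethyl bridge as C2. The forward plan would attach C6 at C7 and bridge to the anti methyl group of C2. It was turned down because that methyl group (the future C3) is unactivated. The only handle near it is the C7 carbonyl. A C7 alkoxy radical would open the cyclobutane faster than it abstracts hydrogen, and a directing hydroxyl on C7 would occupy the position that C6 must take. In addition, the rearrangement passes through a ring-opened achiral vinylketene, by which enantiomeric purity can be lost. The pool would buy the cyclobutane and leave the hardest C–H functionalisation.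

Alternative 3: intramolecular enolate alkylation, the classical way to 1,3-bridged cyclobutanes. Cutting C1–C7 leads to the 6–7-fused keto mesylate A4; the forward key step is a 4-exo-tet displacement of the C7 sulfonate by the α′-enolate (C1) of the enone. It was turned down for three reasons.
- C7 is a secondary neopentyl centre next to quaternary C6, so SN2 is very slow and elimination or γ-deprotonation of the enone should win.
- All other stereocentres, including the quaternary C2 and C6, would have to be built first on a flexible bicycle with no element that relays them.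
- The three esters would not survive the strong base, which adds protecting-group steps.

Key step: step 7

## Route

Remark on the chemistry: all polycyclic intermediates carry the locants of the target (C1–C12), also before the seven-membered ring exists. The chiral catalysts of steps 2 and 11 are meant in the enantiomeric form that gives the stated configuration.

Step 1
Reactants: 1 methyl 3-methylbut-2-enoate
Product: 2 tert-butyl[(1-methoxy-3-methylbuta-1,3-dien-1-yl)oxy]dimethylsilane
Conditions: LiN(iPr)2, THF/DMPU, −78 °C; TBSCl, −78 °C → rt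
Reagents that add atoms: tert-butyldimethylsilyl chloride, CC(C)(C)[Si](C)(C)Cl
Why: Kinetic γ-deprotonation of the senecioate and O-silylation of the extended enolate give the silyl dienolate; no stereocentre is formed.

Step 2
Reactants: 2 tert-butyl[(1-methoxy-3-methylbuta-1,3-dien-1-yl)oxy]dimethylsilane; 3 3-methylbut-2-enal
Product: 4 methyl (2E,5S)-5-hydroxy-3,7-dimethylocta-2,6-dienoate
Conditions: SiCl4 (1.1 equiv), chiral binaphthyldiamine-derived bisphosphoramide (5 mol%), iPr2NEt (0.1 equiv), CH2Cl2, −78 °C; aq. NaHCO3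
Reagents that add atoms: none
Why: Catalytic enantioselective vinylogous Mukaiyama aldol addition: the dienolate attacks through its γ-carbon the conjugated aldehyde bound to the chiral phosphoramide–silicon Lewis acid, which selects the aldehyde face and sets C5 (the later C11) as S. The 2E-enoate is expected and matters for step 7.

Step 3
Reactants: 4 methyl (2E,5S)-5-hydroxy-3,7-dimethylocta-2,6-dienoate
Product: 5 methyl (2E,5S)-5-[(tert-butyldimethylsilyl)oxy]-3,7-dimethylocta-2,6-dienoate
Conditions: TBSCl, imidazole, DMF, rt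
Reagents that add atoms: tert-butyldimethylsilyl chloride, CC(C)(C)[Si](C)(C)Cl
Why: Standard silylation; a silyl ether is chosen because it is a poor leaving group at this allylic position and lasts until step 19.

Step 4
Reactants: 5 methyl (2E,5S)-5-[(tert-butyldimethylsilyl)oxy]-3,7-dimethylocta-2,6-dienoate
Product: 6 methyl (2E,5S,6E)-5-[(tert-butyldimethylsilyl)oxy]-8-hydroxy-3,7-dimethylocta-2,6-dienoate
Conditions: SeO2 (0.3 equiv), t-BuOOH (3 equiv), salicylic acid (0.1 equiv), CH2Cl2, 0 °C → rt
Reagents that add atoms: tert-butyl hydroperoxide, CC(C)(C)OO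
Why: Allylic oxidation with SeO2 (ene reaction, then [2,3]-shift) should take place at the E-methyl group of the electron-rich trisubstituted alkene, while the enoate alkene is deactivated. The E-geometry of the new allylic alcohol later places C3 anti on C2.

Step 5
Reactants: 6 methyl (2E,5S,6E)-5-[(tert-butyldimethylsilyl)oxy]-8-hydroxy-3,7-dimethylocta-2,6-dienoate
Product: 7 (2E,5S,6E)-5-[(tert-butyldimethylsilyl)oxy]-8-hydroxy-3,7-dimethylocta-2,6-dienoic acid
Conditions: LiOH·H2O, THF/MeOH/H2O, 45 °C; 1 M HCl to pH 3, 0 °C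
Reagents that add atoms: none
Why: Saponification before the labile primary silyl ether is put on; the secondary silyl ether should survive.

Step 6
Reactants: 7 (2E,5S,6E)-5-[(tert-butyldimethylsilyl)oxy]-8-hydroxy-3,7-dimethylocta-2,6-dienoic acid
Product: 9 (2E,5S,6E)-5-[(tert-butyldimethylsilyl)oxy]-3,7-dimethyl-8-[(triethylsilyl)oxy]octa-2,6-dienoic acid, via bis-silylated triethylsilyl ester 8 (not isolated)
Conditions: TESCl (2.5 equiv), imidazole, CH2Cl2, 0 °C; then K2CO3, MeOH/H2O, 0 °C, 10 min; pH 5 buffer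
Reagents that add atoms: triethylsilyl chloride, CC[Si](Cl)(CC)CC
Why: Silylation of hydroxyl and carboxyl, then selective methanolysis of the much more labile silyl ester. The primary triethylsilyl ether is chosen because Swern conditions turn it directly into the aldehyde in step 10.

Step 7
Reactants: 9 (2E,5S,6E)-5-[(tert-butyldimethylsilyl)oxy]-3,7-dimethyl-8-[(triethylsilyl)oxy]octa-2,6-dienoic acid
Product: 12 (1R,2R,8R,11S)-11-[(tert-butyldimethylsilyl)oxy]-2-methyl-9-methylidene-2-{[(triethylsilyl)oxy]methyl}bicyclo[3.1.1]heptan-7-one (target locants: C7 ketone bridge, C2 the other one-carbon bridge with CH2OSi anti to the C9–C11 bridge, OSi on C11 on the side of C7), via acid chloride 10 (not isolated), via vinylketene 11 (not isolated)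
Conditions: 1-chloro-N,N,2-trimethylprop-1-en-1-amine (1.2 equiv), CH2Cl2, 0 °C → rt; then slow addition to Et3N (5 equiv), toluene, 110 °C, 0.005 M
Reagents that add atoms: none
Why: Et3N removes a proton from the 3-methyl group, which lies cis to the acyl group in the 2E-chloride 10, and loss of chloride gives vinylketene 11; this undergoes a thermal, asynchronous intramolecular ketene–alkene [2+2] cycloaddition. The closest known reaction type is the intramolecular [2+2] cycloaddition of vinylketenes made from geranic- and farnesic-type acid chlorides, which gives 2-methylidenebicyclo[3.1.1]heptan-6-ones. The electrophilic ketene carbon C7 bonds to the less substituted alkene carbon C1 and closes the six-membered ring C7–C8–C9–C10–C11–C1 (6-exo with respect to C1=C2); the ketene α-carbon C8 then bonds to C2, where positive charge builds up on a tertiary carbon, and closes the cyclobutane in the crossed, bridged mode. C2 is set by the E-geometry of the alkene, which is added to suprafacially, so the methyl group that was cis to the tether ends syn to the three-carbon bridge and CH2OSi anti. C1 and C8 can only form as the cis-bridged pair. The absolute sense comes from C11: to avoid A1,3 strain with the C2 methyl group, C11–H sits inside and the silyloxy group outside, so the tether reaches only one alkene face and C1, C2 and C8 are relayed from the one catalytically set centre. The step needs regioselectivity for the crossed over the fused bicyclo[3.2.0] mode, secured by the polarisation of the trisubstituted alkene. It also needs the right site of dienolisation, secured by the 2E-geometry, and facial selectivity, secured by the allylic silyloxy group.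

Step 8
Reactants: 12 (1R,2R,8R,11S)-11-[(tert-butyldimethylsilyl)oxy]-2-methyl-9-methylidene-2-{[(triethylsilyl)oxy]methyl}bicyclo[3.1.1]heptan-7-one; 13 allyl (diethoxyphosphoryl)acetate
Product: 14 allyl 2-[(1R,2R,8S,11S)-11-[(tert-butyldimethylsilyl)oxy]-2-methyl-9-methylidene-2-{[(triethylsilyl)oxy]methyl}bicyclo[3.1.1]hept-7-ylidene]acetate (both alkene isomers)
Conditions: NaH, THF, 0 → 50 °C
Reagents that add atoms: none
Why: Horner–Wadsworth–Emmons olefination; the cyclobutanone is reactive because addition relieves strain and neither bridgehead α-carbon can enolise. The alkene geometry is of no consequence because C6 and C7 become sp3 in step 9.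

Step 9
Reactants: 14 allyl 2-[(1R,2R,8S,11S)-11-[(tert-butyldimethylsilyl)oxy]-2-methyl-9-methylidene-2-{[(triethylsilyl)oxy]methyl}bicyclo[3.1.1]hept-7-ylidene]acetate
Product: 15 allyl 2-[(1R,2R,7S,8R,11S)-11-[(tert-butyldimethylsilyl)oxy]-2-methyl-9-methylidene-2-{[(triethylsilyl)oxy]methyl}bicyclo[3.1.1]hept-7-yl]acetate
Conditions: Cu(OAc)2·H2O (5 mol%), 1,2-bis(diphenylphosphino)benzene (5 mol%), (EtO)2MeSiH (2 equiv), t-BuOH (2 equiv), toluene, rt
Reagents that add atoms: none
Why: Copper hydride conjugate reduction of a β,β-disubstituted enoate, chemoselective over the isolated methylidene group and the allyl ester. Hydride should reach C7 from the side of the three-carbon bridge, since the other face is blocked 1,3-diaxially by the CH2OSi group on C2; C7 becomes S with CH2CO2allyl cis to C3.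

Step 10
Reactants: 15 allyl 2-[(1R,2R,7S,8R,11S)-11-[(tert-butyldimethylsilyl)oxy]-2-methyl-9-methylidene-2-{[(triethylsilyl)oxy]methyl}bicyclo[3.1.1]hept-7-yl]acetate
Product: 16 allyl 2-[(1R,2R,7S,8R,11S)-11-[(tert-butyldimethylsilyl)oxy]-2-formyl-2-methyl-9-methylidenebicyclo[3.1.1]hept-7-yl]acetate
Conditions: (COCl)2, DMSO, CH2Cl2, −78 → −40 °C; Et3N, → 0 °C
Reagents that add atoms: none
Why: Swern conditions convert primary triethylsilyl ethers directly into aldehydes (silyl transfer to chloride, then the usual alkoxysulfonium elimination), while the secondary tert-butyldimethylsilyl ether stays; the aldehyde has no α-hydrogen.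

Step 11
Reactants: 16 allyl 2-[(1R,2R,7S,8R,11S)-11-[(tert-butyldimethylsilyl)oxy]-2-formyl-2-methyl-9-methylidenebicyclo[3.1.1]hept-7-yl]acetate
Product: 17 allyl 2-{(1R,2R,7S,8R,11S)-11-[(tert-butyldimethylsilyl)oxy]-2-methyl-9-methylidene-2-[(2R)-4-oxooxetan-2-yl]bicyclo[3.1.1]hept-7-yl}acetate (oxetane C2 is C3 of the target)
Conditions: AcBr (2 equiv), iPr2NEt (2.5 equiv), AlMe3/chiral bis(sulfonamide) triamine ligand (15 mol%), CH2Cl2, −50 °C
Reagents that add atoms: acetyl bromide, CC(=O)Br
Why: Catalytic asymmetric acyl halide–aldehyde cyclocondensation: ketene made in the flask adds in a [2+2] sense to the aldehyde bound to the chiral aluminium Lewis acid. The two aldehyde faces are nearly alike in the substrate, so the catalyst should set C3 (R); the β-lactone is at once a protected aldol and an activated acyl donor for C5.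

Step 12
Reactants: 17 allyl 2-{(1R,2R,7S,8R,11S)-11-[(tert-butyldimethylsilyl)oxy]-2-methyl-9-methylidene-2-[(2R)-4-oxooxetan-2-yl]bicyclo[3.1.1]hept-7-yl}acetate
Product: 18 allyl (1R,2R,3R,7S,8R,11S)-11-[(tert-butyldimethylsilyl)oxy]-3-hydroxy-2-methyl-9-methylidene-5-oxotricyclo[5.4.0.0^{2,8}]undecane-6-carboxylate (C6 epimers and enol)
Conditions: LiN(SiMe3)2 (2.2 equiv), THF, −78 → −30 °C; AcOH
Reagents that add atoms: none
Why: Claisen-type (Dieckmann) acylation: the C6 ester enolate attacks the strained lactone carbonyl C5 (7-exo-trig), as ester enolates do with β-lactones to give δ-hydroxy-β-keto esters. An enolate of the lactone cannot eliminate and should re-equilibrate, and the doubly deprotonated product is the sink. C3 keeps its configuration because the acyl–oxygen bond breaks.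

Step 13
Reactants: 18 allyl (1R,2R,3R,7S,8R,11S)-11-[(tert-butyldimethylsilyl)oxy]-3-hydroxy-2-methyl-9-methylidene-5-oxotricyclo[5.4.0.0^{2,8}]undecane-6-carboxylate
Product: 19 allyl (1R,2R,3R,6R,7S,8R,11S)-11-[(tert-butyldimethylsilyl)oxy]-3-hydroxy-2,6-dimethyl-9-methylidene-5-oxotricyclo[5.4.0.0^{2,8}]undecane-6-carboxylate
Conditions: MeI (3 equiv), K2CO3 (1.5 equiv), acetone, 0 °C → rt
Reagents that add atoms: iodomethane, CI
Why: C-Alkylation of the β-keto ester enolate, the only acidic site under carbonate. The C3 hydroxyl, hydrogen-bonded (or potassium-bridged) to the C5 enolate oxygen, is held pseudo-axial over the face of C6 on its own side, so MeI should enter from the other face; the methyl group then ends trans and the ester cis to C3–O. The mild base avoids retro-aldol cleavage.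

Step 14
Reactants: 19 allyl (1R,2R,3R,6R,7S,8R,11S)-11-[(tert-butyldimethylsilyl)oxy]-3-hydroxy-2,6-dimethyl-9-methylidene-5-oxotricyclo[5.4.0.0^{2,8}]undecane-6-carboxylate; 3 3-methylbut-2-enal
Product: 20 allyl (1R,2R,3R,5R,6R,7S,8R,11S)-11-[(tert-butyldimethylsilyl)oxy]-5-hydroxy-2,6-dimethyl-9-methylidene-3-[(3-methylbut-2-enoyl)oxy]tricyclo[5.4.0.0^{2,8}]undecane-6-carboxylate
Conditions: 3 (6 equiv), SmI2 (0.3 equiv), THF, −10 °C
Reagents that add atoms: none
Why: Evans–Tishchenko reaction: the samarium-bound hemiacetal of C3–OH and the aldehyde passes its hydride to C5 through a six-membered transition state from the side of O3. This should give the anti C5 carbinol (R) and leave O3 as the senecioate; the β,β-disubstituted enal resists conjugate addition. The two neopentyl carbinols are thus differentiated and the senecioate is made without an acyl chloride.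

Step 15
Reactants: 20 allyl (1R,2R,3R,5R,6R,7S,8R,11S)-11-[(tert-butyldimethylsilyl)oxy]-5-hydroxy-2,6-dimethyl-9-methylidene-3-[(3-methylbut-2-enoyl)oxy]tricyclo[5.4.0.0^{2,8}]undecane-6-carboxylate
Product: 21 (1R,2R,3R,5R,6R,7S,8R,11S)-11-[(tert-butyldimethylsilyl)oxy]-5-hydroxy-2,6-dimethyl-9-methylidene-3-[(3-methylbut-2-enoyl)oxy]tricyclo[5.4.0.0^{2,8}]undecane-6-carboxylic acid
Conditions: Pd(PPh3)4 (5 mol%), morpholine (3 equiv), THF, rt; pH 4 buffer
Reagents that add atoms: none
Why: Tsuji–Trost deallylation: the π-allyl complex is trapped by morpholine under neutral conditions, and the cleavage does not depend on the hindrance at the quaternary acyl carbon. It is placed after step 14 because a β-keto acid would lose CO2.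

Step 16
Reactants: 21 (1R,2R,3R,5R,6R,7S,8R,11S)-11-[(tert-butyldimethylsilyl)oxy]-5-hydroxy-2,6-dimethyl-9-methylidene-3-[(3-methylbut-2-enoyl)oxy]tricyclo[5.4.0.0^{2,8}]undecane-6-carboxylic acid
Product: 23 (1R,2R,3R,5R,6S,7S,8R,11S)-11-[(tert-butyldimethylsilyl)oxy]-5-hydroxy-6-(hydroxymethyl)-2,6-dimethyl-9-methylidenetricyclo[5.4.0.0^{2,8}]undec-3-yl 3-methylbut-2-enoate, via acyl fluoride 22 (not isolated)
Conditions: cyanuric fluoride, pyridine, CH2Cl2, −10 °C; then NaBH4, MeOH/THF, 0 °C
Reagents that add atoms: none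
Why: The hindered acid is activated as the small, stable acyl fluoride, which borohydride reduces to the primary alcohol well before it touches the conjugated ester; borane is avoided because of the methylidene group. C5–OH is left free to exclude acyl migration.

Step 17
Reactants: 23 (1R,2R,3R,5R,6S,7S,8R,11S)-11-[(tert-butyldimethylsilyl)oxy]-5-hydroxy-6-(hydroxymethyl)-2,6-dimethyl-9-methylidenetricyclo[5.4.0.0^{2,8}]undec-3-yl 3-methylbut-2-enoate; 24 (2Z)-2-methylbut-2-enoic acid (angelic acid)
Product: 26 [(1R,2R,3R,5R,6S,7S,8R,11S)-11-[(tert-butyldimethylsilyl)oxy]-5-hydroxy-2,6-dimethyl-9-methylidene-3-[(3-methylbut-2-enoyl)oxy]tricyclo[5.4.0.0^{2,8}]undec-6-yl]methyl (2Z)-2-methylbut-2-enoate, via angelic trichlorobenzoic anhydride 25 (not isolated)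
Conditions: 24 (1.5 equiv), 2,4,6-trichlorobenzoyl chloride, Et3N, toluene, rt; then 23, 60 °C, no DMAP
Reagents that add atoms: none
Why: Yamaguchi esterification through the mixed anhydride, run without nucleophilic catalyst and at moderate temperature to keep the Z-geometry. The primary hydroxyl should react well ahead of the neopentyl secondary C5–OH.

Step 18
Reactants: 26 [(1R,2R,3R,5R,6S,7S,8R,11S)-11-[(tert-butyldimethylsilyl)oxy]-5-hydroxy-2,6-dimethyl-9-methylidene-3-[(3-methylbut-2-enoyl)oxy]tricyclo[5.4.0.0^{2,8}]undec-6-yl]methyl (2Z)-2-methylbut-2-enoate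
Product: 27 [(1R,2R,3R,5R,6S,7S,8R,11S)-5-acetoxy-11-[(tert-butyldimethylsilyl)oxy]-2,6-dimethyl-9-methylidene-3-[(3-methylbut-2-enoyl)oxy]tricyclo[5.4.0.0^{2,8}]undec-6-yl]methyl (2Z)-2-methylbut-2-enoate
Conditions: Ac2O, DMAP (0.2 equiv), pyridine, rt
Reagents that add atoms: acetic anhydride, CC(=O)OC(C)=O
Why: DMAP-catalysed acetylation of the one remaining hydroxyl; the angelate is not activated under these conditions.

Step 19
Reactants: 27 [(1R,2R,3R,5R,6S,7S,8R,11S)-5-acetoxy-11-[(tert-butyldimethylsilyl)oxy]-2,6-dimethyl-9-methylidene-3-[(3-methylbut-2-enoyl)oxy]tricyclo[5.4.0.0^{2,8}]undec-6-yl]methyl (2Z)-2-methylbut-2-enoate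
Product: 28 [(1R,2R,3R,5R,6S,7S,8R,11S)-5-acetoxy-11-hydroxy-2,6-dimethyl-9-methylidene-3-[(3-methylbut-2-enoyl)oxy]tricyclo[5.4.0.0^{2,8}]undec-6-yl]methyl (2Z)-2-methylbut-2-enoate
Conditions: HF·pyridine, pyridine, THF, 0 °C → rt
Reagents that add atoms: none
Why: Buffered fluoride desilylation; it avoids the basic conditions that could move acyl groups or isomerise the angelate.

Step 20
Reactants: 28 [(1R,2R,3R,5R,6S,7S,8R,11S)-5-acetoxy-11-hydroxy-2,6-dimethyl-9-methylidene-3-[(3-methylbut-2-enoyl)oxy]tricyclo[5.4.0.0^{2,8}]undec-6-yl]methyl (2Z)-2-methylbut-2-enoate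
Product: 30 [(1R,2R,3R,5R,6S,7S,8R)-5-acetoxy-2,6,9-trimethyl-3-[(3-methylbut-2-enoyl)oxy]-11-oxotricyclo[5.4.0.0^{2,8}]undec-9-en-6-yl]methyl (2Z)-2-methylbut-2-enoate, via methylidene ketone 29 (not isolated)
Conditions: Dess–Martin periodinane, NaHCO3, CH2Cl2, 0 °C → rt; then DBU (0.2 equiv), 0 °C
Reagents that add atoms: none
Why: Oxidation of the C11 carbinol gives the β,γ-unsaturated ketone, whose doubly activated C10–H lets a catalytic amidine base move the double bond into conjugation (C9=C10 with the C9 methyl group). C1 is a bridgehead and cannot epimerise, and the temporary C11 stereocentre is erased.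

## Compound list

1 | methyl 3-methylbut-2-enoate | COC(=O)C=C(C)C | starting material
2 | tert-butyl[(1-methoxy-3-methylbuta-1,3-dien-1-yl)oxy]dimethylsilane | COC(O[Si](C)(C)C(C)(C)C)=CC(C)=C | intermediate
3 | 3-methylbut-2-enal | CC(C)=CC=O | starting material
4 | methyl (2E,5S)-5-hydroxy-3,7-dimethylocta-2,6-dienoate | COC(=O)/C=C(\C)C[C@H](O)C=C(C)C | intermediate
5 | methyl (2E,5S)-5-[(tert-butyldimethylsilyl)oxy]-3,7-dimethylocta-2,6-dienoate | COC(=O)/C=C(\C)C[C@H](O[Si](C)(C)C(C)(C)C)C=C(C)C | intermediate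
6 | methyl (2E,5S,6E)-5-[(tert-butyldimethylsilyl)oxy]-8-hydroxy-3,7-dimethylocta-2,6-dienoate | COC(=O)/C=C(\C)C[C@H](O[Si](C)(C)C(C)(C)C)/C=C(\C)CO | intermediate
7 | (2E,5S,6E)-5-[(tert-butyldimethylsilyl)oxy]-8-hydroxy-3,7-dimethylocta-2,6-dienoic acid | OC(=O)/C=C(\C)C[C@H](O[Si](C)(C)C(C)(C)C)/C=C(\C)CO | intermediate
8 | triethylsilyl (2E,5S,6E)-5-[(tert-butyldimethylsilyl)oxy]-3,7-dimethyl-8-[(triethylsilyl)oxy]octa-2,6-dienoate | CC[Si](CC)(CC)OC(=O)/C=C(\C)C[C@H](O[Si](C)(C)C(C)(C)C)/C=C(\C)CO[Si](CC)(CC)CC | intermediate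
9 | (2E,5S,6E)-5-[(tert-butyldimethylsilyl)oxy]-3,7-dimethyl-8-[(triethylsilyl)oxy]octa-2,6-dienoic acid | OC(=O)/C=C(\C)C[C@H](O[Si](C)(C)C(C)(C)C)/C=C(\C)CO[Si](CC)(CC)CC | intermediate
10 | (2E,5S,6E)-5-[(tert-butyldimethylsilyl)oxy]-3,7-dimethyl-8-[(triethylsilyl)oxy]octa-2,6-dienoyl chloride | ClC(=O)/C=C(\C)C[C@H](O[Si](C)(C)C(C)(C)C)/C=C(\C)CO[Si](CC)(CC)CC | intermediate
11 | (5S,6E)-5-[(tert-butyldimethylsilyl)oxy]-7-methyl-3-methylidene-8-[(triethylsilyl)oxy]octa-1,6-dien-1-one (vinylketene) | O=C=CC(=C)C[C@H](O[Si](C)(C)C(C)(C)C)/C=C(\C)CO[Si](CC)(CC)CC | intermediate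
12 | (1R,2R,8R,11S)-11-[(tert-butyldimethylsilyl)oxy]-2-methyl-9-methylidene-2-{[(triethylsilyl)oxy]methyl}bicyclo[3.1.1]heptan-7-one (target locants) | O=C1[C@H]2[C@@H](O[Si](C)(C)C(C)(C)C)CC(=C)[C@@H]1[C@@]2(C)CO[Si](CC)(CC)CC | intermediate
13 | allyl (diethoxyphosphoryl)acetate | C=CCOC(=O)CP(=O)(OCC)OCC | starting material
14 | allyl 2-[(1R,2R,8S,11S)-11-[(tert-butyldimethylsilyl)oxy]-2-methyl-9-methylidene-2-{[(triethylsilyl)oxy]methyl}bicyclo[3.1.1]hept-7-ylidene]acetate (both alkene isomers) | C=CCOC(=O)C=C1[C@H]2[C@@H](O[Si](C)(C)C(C)(C)C)CC(=C)[C@@H]1[C@@]2(C)CO[Si](CC)(CC)CC | intermediate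
15 | allyl 2-[(1R,2R,7S,8R,11S)-11-[(tert-butyldimethylsilyl)oxy]-2-methyl-9-methylidene-2-{[(triethylsilyl)oxy]methyl}bicyclo[3.1.1]hept-7-yl]acetate | C=CCOC(=O)C[C@@H]1[C@H]2[C@@H](O[Si](C)(C)C(C)(C)C)CC(=C)[C@@H]1[C@@]2(C)CO[Si](CC)(CC)CC | intermediate
16 | allyl 2-[(1R,2R,7S,8R,11S)-11-[(tert-butyldimethylsilyl)oxy]-2-formyl-2-methyl-9-methylidenebicyclo[3.1.1]hept-7-yl]acetate | C=CCOC(=O)C[C@@H]1[C@H]2[C@@H](O[Si](C)(C)C(C)(C)C)CC(=C)[C@@H]1[C@@]2(C)C=O | intermediate
17 | allyl 2-{(1R,2R,7S,8R,11S)-11-[(tert-butyldimethylsilyl)oxy]-2-methyl-9-methylidene-2-[(2R)-4-oxooxetan-2-yl]bicyclo[3.1.1]hept-7-yl}acetate | C=CCOC(=O)C[C@@H]1[C@H]2[C@@H](O[Si](C)(C)C(C)(C)C)CC(=C)[C@@H]1[C@@]2(C)[C@H]3CC(=O)O3 | intermediate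
18 | allyl (1R,2R,3R,7S,8R,11S)-11-[(tert-butyldimethylsilyl)oxy]-3-hydroxy-2-methyl-9-methylidene-5-oxotricyclo[5.4.0.0^{2,8}]undecane-6-carboxylate (C6 epimers and enol) | C=CCOC(=O)C1[C@@H]2[C@H]3[C@@H](O[Si](C)(C)C(C)(C)C)CC(=C)[C@@H]2[C@@]3(C)[C@H](O)CC1=O | intermediate
19 | allyl (1R,2R,3R,6R,7S,8R,11S)-11-[(tert-butyldimethylsilyl)oxy]-3-hydroxy-2,6-dimethyl-9-methylidene-5-oxotricyclo[5.4.0.0^{2,8}]undecane-6-carboxylate | C=CCOC(=O)[C@]1(C)[C@@H]2[C@H]3[C@@H](O[Si](C)(C)C(C)(C)C)CC(=C)[C@@H]2[C@@]3(C)[C@H](O)CC1=O | intermediate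
20 | allyl (1R,2R,3R,5R,6R,7S,8R,11S)-11-[(tert-butyldimethylsilyl)oxy]-5-hydroxy-2,6-dimethyl-9-methylidene-3-[(3-methylbut-2-enoyl)oxy]tricyclo[5.4.0.0^{2,8}]undecane-6-carboxylate | C=CCOC(=O)[C@]1(C)[C@@H]2[C@H]3[C@@H](O[Si](C)(C)C(C)(C)C)CC(=C)[C@@H]2[C@@]3(C)[C@H](OC(=O)C=C(C)C)C[C@H]1O | intermediate
21 | (1R,2R,3R,5R,6R,7S,8R,11S)-11-[(tert-butyldimethylsilyl)oxy]-5-hydroxy-2,6-dimethyl-9-methylidene-3-[(3-methylbut-2-enoyl)oxy]tricyclo[5.4.0.0^{2,8}]undecane-6-carboxylic acid | OC(=O)[C@]1(C)[C@@H]2[C@H]3[C@@H](O[Si](C)(C)C(C)(C)C)CC(=C)[C@@H]2[C@@]3(C)[C@H](OC(=O)C=C(C)C)C[C@H]1O | intermediate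
22 | (1R,2R,3R,5R,6R,7S,8R,11S)-11-[(tert-butyldimethylsilyl)oxy]-5-hydroxy-2,6-dimethyl-9-methylidene-3-[(3-methylbut-2-enoyl)oxy]tricyclo[5.4.0.0^{2,8}]undecane-6-carbonyl fluoride | FC(=O)[C@]1(C)[C@@H]2[C@H]3[C@@H](O[Si](C)(C)C(C)(C)C)CC(=C)[C@@H]2[C@@]3(C)[C@H](OC(=O)C=C(C)C)C[C@H]1O | intermediate
23 | (1R,2R,3R,5R,6S,7S,8R,11S)-11-[(tert-butyldimethylsilyl)oxy]-5-hydroxy-6-(hydroxymethyl)-2,6-dimethyl-9-methylidenetricyclo[5.4.0.0^{2,8}]undec-3-yl 3-methylbut-2-enoate | OC[C@]1(C)[C@@H]2[C@H]3[C@@H](O[Si](C)(C)C(C)(C)C)CC(=C)[C@@H]2[C@@]3(C)[C@H](OC(=O)C=C(C)C)C[C@H]1O | intermediate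
24 | (2Z)-2-methylbut-2-enoic acid (angelic acid) | C/C=C(/C)C(=O)O | starting material
25 | (2Z)-2-methylbut-2-enoic 2,4,6-trichlorobenzoic anhydride | C/C=C(/C)C(=O)OC(=O)c1c(Cl)cc(Cl)cc1Cl | intermediate
26 | [(1R,2R,3R,5R,6S,7S,8R,11S)-11-[(tert-butyldimethylsilyl)oxy]-5-hydroxy-2,6-dimethyl-9-methylidene-3-[(3-methylbut-2-enoyl)oxy]tricyclo[5.4.0.0^{2,8}]undec-6-yl]methyl (2Z)-2-methylbut-2-enoate | C/C=C(/C)C(=O)OC[C@]1(C)[C@@H]2[C@H]3[C@@H](O[Si](C)(C)C(C)(C)C)CC(=C)[C@@H]2[C@@]3(C)[C@H](OC(=O)C=C(C)C)C[C@H]1O | intermediate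
27 | [(1R,2R,3R,5R,6S,7S,8R,11S)-5-acetoxy-11-[(tert-butyldimethylsilyl)oxy]-2,6-dimethyl-9-methylidene-3-[(3-methylbut-2-enoyl)oxy]tricyclo[5.4.0.0^{2,8}]undec-6-yl]methyl (2Z)-2-methylbut-2-enoate | C/C=C(/C)C(=O)OC[C@]1(C)[C@@H]2[C@H]3[C@@H](O[Si](C)(C)C(C)(C)C)CC(=C)[C@@H]2[C@@]3(C)[C@H](OC(=O)C=C(C)C)C[C@H]1OC(C)=O | intermediate
28 | [(1R,2R,3R,5R,6S,7S,8R,11S)-5-acetoxy-11-hydroxy-2,6-dimethyl-9-methylidene-3-[(3-methylbut-2-enoyl)oxy]tricyclo[5.4.0.0^{2,8}]undec-6-yl]methyl (2Z)-2-methylbut-2-enoate | C/C=C(/C)C(=O)OC[C@]1(C)[C@@H]2[C@H]3[C@@H](O)CC(=C)[C@@H]2[C@@]3(C)[C@H](OC(=O)C=C(C)C)C[C@H]1OC(C)=O | intermediate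
29 | [(1R,2R,3R,5R,6S,7S,8R)-5-acetoxy-2,6-dimethyl-9-methylidene-3-[(3-methylbut-2-enoyl)oxy]-11-oxotricyclo[5.4.0.0^{2,8}]undec-6-yl]methyl (2Z)-2-methylbut-2-enoate | C/C=C(/C)C(=O)OC[C@]1(C)[C@@H]2[C@H]3C(=O)CC(=C)[C@@H]2[C@@]3(C)[C@H](OC(=O)C=C(C)C)C[C@H]1OC(C)=O | intermediate
30 | [(1R,2R,3R,5R,6S,7S,8R)-5-acetoxy-2,6,9-trimethyl-3-[(3-methylbut-2-enoyl)oxy]-11-oxotricyclo[5.4.0.0^{2,8}]undec-9-en-6-yl]methyl (2Z)-2-methylbut-2-enoate | C/C=C(/C)C(=O)OC[C@]1(C)[C@@H]2[C@H]3C(=O)C=C(C)[C@@H]2[C@@]3(C)[C@H](OC(=O)C=C(C)C)C[C@H]1OC(C)=O | target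

## Step count and least certain steps

Total step count: 20. Longest linear sequence: 20 steps (1 → 30); 3, 13 and 24 enter as bought fragments.

**Step 7 (key step).** The dienolisation may take place at C4 instead of the 3-methyl group and give the isomeric dienylketene. The alkene, which carries two allylic C–O bonds, may be too electron-poor, so that ketene dimerisation and oligomerisation win. The facial control by the C11 silyloxy group may be incomplete. Fallback, from acid 9: deconjugation through its dianion (LiN(iPr)2, kinetic protonation at C2) should give (5S,6E)-5-[(tert-butyldimethylsilyl)oxy]-7-methyl-3-methylidene-8-[(triethylsilyl)oxy]oct-6-enoic acid F1. Coupling with pyrrolidine gives its pyrrolidine amide F2. Activation with Tf2O and 2,4,6-collidine in 1,2-dichloroethane at 80 °C forms a keteniminium salt by simple α-deprotonation. This species is far more electrophilic than the ketene and should undergo the same crossed [2+2] cycloaddition; aqueous NaHCO3 hydrolysis of the iminium salt returns to 12.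

**Step 11.** Addition to the α-quaternary, 1,3-diaxially crowded aldehyde may be slow, so that ketene dimerisation competes, and the catalyst may lose face control on so hindered a substrate. Fallback, from 16: an auxiliary-controlled acetate aldol addition with the titanium enolate (TiCl4, iPr2NEt) of (4S)-3-acetyl-4-isopropyl-1,3-thiazolidine-2-thione (or its enantiomer, as the 3R adduct requires) should give the β-hydroxy acyl thiazolidinethione F3. Mild hydrolysis (LiOH, H2O2, 0 °C) gives the β-hydroxy acid F4. Lactonisation by carboxyl activation (PhSO2Cl, pyridine, 0 °C), with retention at C3, comes back to 17.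

**Step 12.** The base may enolise the β-lactone instead of the allyl ester, intermolecular Claisen condensation may compete with closure of the seven-membered ring, and the bicyclic tetrahedral intermediate is strained. Fallback, from 17: aminolysis with MeONHMe·HCl/Me2AlCl should give the β-hydroxy Weinreb amide F5. Its amide α-hydrogens are much less acidic than those of the ester, so LiN(SiMe3)2 (3.2 equiv) should form the alkoxide and only the C6 ester enolate. This enolate acylates on the Weinreb amide through the stable chelated adduct and returns to 18 after acidic work-up.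

**Step 13.** The facial selectivity of the methylation may be poor, because the seven-membered ring is flexible and the hydrogen bond that holds C3–O over one face is weak; O-alkylation and lactonisation of C3–OH onto the ester are further side paths. Fallback, from 18: condensation with tert-butyl L-valinate (or its enantiomer) should give the chiral enamino ester F6. Lithiation (LiN(iPr)2) and methylation under auxiliary control, then aqueous acid, come back to 19.

**Step 14.** With an α,β-unsaturated aldehyde the samarium catalyst may be consumed by pinacol or Tishchenko dimerisation, and hemiacetal formation at the hindered C3 hydroxyl may be slow. Fallback, from 19: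
- directed reduction with Me4NBH(OAc)3 (MeCN/AcOH, −20 °C) should give the anti-diol F7;
- LiAlH4 gives the triol F8;
- 2,2-dimethoxypropane and PPTS close the only possible six-membered acetal (O5/O12) to the acetonide F9, leaving C3–OH free;
- esterification with 3-methylbut-2-enoic acid (DCC, DMAP) gives the senecioate F10;
- aqueous acetic acid removes the acetal and returns to 23.

## Further compounds

F1 | step 7 | (5S,6E)-5-[(tert-butyldimethylsilyl)oxy]-7-methyl-3-methylidene-8-[(triethylsilyl)oxy]oct-6-enoic acid | OC(=O)CC(=C)C[C@H](O[Si](C)(C)C(C)(C)C)/C=C(\C)CO[Si](CC)(CC)CC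
F2 | step 7 | (5S,6E)-5-[(tert-butyldimethylsilyl)oxy]-7-methyl-3-methylidene-1-(pyrrolidin-1-yl)-8-[(triethylsilyl)oxy]oct-6-en-1-one | O=C(CC(=C)C[C@H](O[Si](C)(C)C(C)(C)C)/C=C(\C)CO[Si](CC)(CC)CC)N1CCCC1
F3 | step 11 | allyl 2-[(1R,2R,7S,8R,11S)-11-[(tert-butyldimethylsilyl)oxy]-2-{(1R)-1-hydroxy-3-oxo-3-[(4S)-4-isopropyl-2-thioxo-1,3-thiazolidin-3-yl]propyl}-2-methyl-9-methylidenebicyclo[3.1.1]hept-7-yl]acetate | C=CCOC(=O)C[C@@H]1[C@H]2[C@@H](O[Si](C)(C)C(C)(C)C)CC(=C)[C@@H]1[C@@]2(C)[C@H](O)CC(=O)N3[C@@H](C(C)C)CSC3=S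
F4 | step 11 | (3R)-3-[(1R,2R,7S,8R,11S)-7-(2-allyloxy-2-oxoethyl)-11-[(tert-butyldimethylsilyl)oxy]-2-methyl-9-methylidenebicyclo[3.1.1]hept-2-yl]-3-hydroxypropanoic acid | C=CCOC(=O)C[C@@H]1[C@H]2[C@@H](O[Si](C)(C)C(C)(C)C)CC(=C)[C@@H]1[C@@]2(C)[C@H](O)CC(O)=O
F5 | step 12 | allyl 2-[(1R,2R,7S,8R,11S)-11-[(tert-butyldimethylsilyl)oxy]-2-{(1R)-1-hydroxy-3-[methoxy(methyl)amino]-3-oxopropyl}-2-methyl-9-methylidenebicyclo[3.1.1]hept-7-yl]acetate | C=CCOC(=O)C[C@@H]1[C@H]2[C@@H](O[Si](C)(C)C(C)(C)C)CC(=C)[C@@H]1[C@@]2(C)[C@H](O)CC(=O)N(C)OC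
F6 | step 13 | allyl (1R,2R,3R,7S,8R,11S)-5-{[(2S)-1-tert-butoxy-3-methyl-1-oxobutan-2-yl]amino}-11-[(tert-butyldimethylsilyl)oxy]-3-hydroxy-2-methyl-9-methylidenetricyclo[5.4.0.0^{2,8}]undec-5-ene-6-carboxylate | C=CCOC(=O)C=1[C@@H]2[C@H]3[C@@H](O[Si](C)(C)C(C)(C)C)CC(=C)[C@@H]2[C@@]3(C)[C@H](O)CC=1N[C@@H](C(C)C)C(=O)OC(C)(C)C
F7 | step 14 | allyl (1R,2R,3R,5R,6R,7S,8R,11S)-11-[(tert-butyldimethylsilyl)oxy]-3,5-dihydroxy-2,6-dimethyl-9-methylidenetricyclo[5.4.0.0^{2,8}]undecane-6-carboxylate | C=CCOC(=O)[C@]1(C)[C@@H]2[C@H]3[C@@H](O[Si](C)(C)C(C)(C)C)CC(=C)[C@@H]2[C@@]3(C)[C@H](O)C[C@H]1O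
F8 | step 14 | (1R,2R,3R,5R,6S,7S,8R,11S)-11-[(tert-butyldimethylsilyl)oxy]-6-(hydroxymethyl)-2,6-dimethyl-9-methylidenetricyclo[5.4.0.0^{2,8}]undecane-3,5-diol | OC[C@]1(C)[C@@H]2[C@H]3[C@@H](O[Si](C)(C)C(C)(C)C)CC(=C)[C@@H]2[C@@]3(C)[C@H](O)C[C@H]1O
F9 | step 14 | O5,O12-isopropylidene acetal of F8 (1,3-dioxane fused at C5–C6, C3–OH free) | CC1(C)OC[C@]2(C)[C@@H]3[C@H]4[C@@H](O[Si](C)(C)C(C)(C)C)CC(=C)[C@@H]3[C@@]4(C)[C@H](O)C[C@H]2O1
F10 | step 14 | O5,O12-isopropylidene acetal of 23 (3-methylbut-2-enoate on O3) | CC1(C)OC[C@]2(C)[C@@H]3[C@H]4[C@@H](O[Si](C)(C)C(C)(C)C)CC(=C)[C@@H]3[C@@]4(C)[C@H](OC(=O)C=C(C)C)C[C@H]2O1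
A1 | alternative 1 | (1E,7E,9Z)-cycloundeca-1,7,9-trien-11-one with the three ester groups of 30 (target locants, C3, C5, C6 as in 30) | O=C1/C=C(/C)\C=C\[C@@](C)(COC(=O)/C(C)=C\C)[C@H](OC(C)=O)C[C@@H](OC(=O)C=C(C)C)/C(C)=C/1
A2 | alternative 2 | (1S,5S)-4,6,6-trimethylbicyclo[3.1.1]hept-3-en-2-one (verbenone) | C1[C@@H]2C(=O)C=C(C)[C@H]1C2(C)C
A3 | alternative 2 | (1R,5S)-2,7,7-trimethylbicyclo[3.1.1]hept-2-en-6-one (chrysanthenone) | O=C1[C@H]2CC=C(C)[C@@H]1C2(C)C
A4 | alternative 3 | 6–7-fused keto mesylate: bicyclo[5.4.0]undec-9-en-11-one with the three ester groups of 30 and a C7 methanesulfonate (target locants, C1–C7 bond missing) | O=C1C[C@]2(C)[C@H](OC(=O)C=C(C)C)C[C@@H](OC(C)=O)[C@](C)(COC(=O)/C(C)=C\C)[C@@H](OS(C)(=O)=O)[C@@H]2C(C)=C1
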